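**Retrosynthetic overview**
- Target 8 comes from acetate 7 by methanolysis of the aryl acetate on ring B.
- 7 comes from diketone 6 by cutting O1–C8a; ring C is the only ring built and is closed last by anodic dehydrogenative C–O bond formation, while rings A and B arrive intact.
- 6 comes from methyl ketone 2 and acid chloride 5 by C-acylation (C2–C3 bond).
- 2 comes from 1 by Friedel–Crafts acetylation; 5 comes from acid 3 through acetate 4.
- Feature: the future C8a is the single C–H carbon of ring A in 6 (C6 of the 2,3,4,5-tetramethoxyphenyl ketone), and ring A, with four methoxy groups, is the arene that should be oxidised first.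

Key step: step 5

Assumption: diketone 6 is drawn and named in the diketo form but should exist and react as its hydrogen-bonded enol; locants such as O1 and C8a refer to the flavone skeleton.

**Route**

Step 1
Reactants: 1 1,2,3,4-tetramethoxybenzene
Product: 2 1-(2,3,4,5-tetramethoxyphenyl)ethanone
Conditions: Ac2O (1.5 equiv), Sc(OSO2CF3)3 (5 mol %), CH3NO2, 50 °C
Reagents that add atoms: acetic anhydride, CC(=O)OC(C)=O
Why: Friedel–Crafts acylation at one of the two equivalent free positions (each ortho and para to a methoxy group), where the new ketone deactivates the ring against a second acylation and the catalytic triflate, unlike stoichiometric AlCl3, should leave the methyl ether ortho to the carbonyl intact.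

Step 2
Reactants: 3 3-hydroxy-4,5-dimethoxybenzoic acid
Product: 4 3-acetoxy-4,5-dimethoxybenzoic acid
Conditions: Ac2O (1.3 equiv), pyridine, DMAP (cat.), 0 °C to rt; then H2O, dilute HCl work-up
Reagents that add atoms: acetic anhydride, CC(=O)OC(C)=O
Why: DMAP-catalysed O-acetylation of the phenol (nucleophilic acyl substitution), with a stir in water before acidification so that the carboxyl group is returned as the free acid and the phenol is left masked as a non-nucleophilic, electron-poor ester.

Step 3
Reactants: 4 3-acetoxy-4,5-dimethoxybenzoic acid
Product: 5 3-acetoxy-4,5-dimethoxybenzoyl chloride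
Conditions: (COCl)2 (1.3 equiv), DMF (cat.), CH2Cl2, 0 °C to rt; concentrated and used crude
Reagents that add atoms: oxalyl chloride, O=C(Cl)C(=O)Cl
Why: acid chloride formation through the catalytic Vilsmeier-type chloroiminium species, under neutral conditions with only gaseous by-products, which the aryl acetate and the methyl ethers should tolerate.

Step 4
Reactants: 2 1-(2,3,4,5-tetramethoxyphenyl)ethanone; 5 3-acetoxy-4,5-dimethoxybenzoyl chloride
Product: 6 1-(3-acetoxy-4,5-dimethoxyphenyl)-3-(2,3,4,5-tetramethoxyphenyl)propane-1,3-dione
Conditions: MgBr2·O(C2H5)2 (2.5 equiv), (i-C3H7)2NC2H5 (3 equiv), CH2Cl2, rt; then 1 M HCl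
Reagents that add atoms: none
Why: soft-enolisation C-acylation (crossed Claisen type), in which magnesium coordination lets the amine deprotonate the methyl ketone, the magnesium enolate attacks the acid chloride at carbon and the product rests as its unreactive magnesium diketonate, all without an alkoxide or amide base that would cleave the acetate.

Step 5
Reactants: 6 1-(3-acetoxy-4,5-dimethoxyphenyl)-3-(2,3,4,5-tetramethoxyphenyl)propane-1,3-dione
Product: 7 3'-acetoxy-5,6,7,8,4',5'-hexamethoxyflavone [5-(5,6,7,8-tetramethoxy-4-oxo-4H-chromen-2-yl)-2,3-dimethoxyphenyl acetate]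
Conditions: graphite anode, Pt cathode, undivided cell, (C4H9)4NBF4 (0.1 M), (CF3)2CHOH, substrate 0.02 M, anode held at the first oxidation wave of 6 (located by cyclic voltammetry), about 2.1 F/mol, 20 °C
Reagents that add atoms: none
Why: Proposed new method: the anode should take one electron from ring A of the enolised diketone, its most electron-rich arene, and the radical cation carries much of its positive charge at C6, the only unsubstituted ring carbon (ortho to the 5-methoxy and para to the 3-methoxy group), where the enol oxygen on the ring B side adds before a second electron and a proton are lost and the arene is restored, the protons being reduced to H2 at the cathode; should the enol be oxidised first, its oxygen-centred radical can reach only the same carbon, so both orders of events converge on the O1–C8a bond. The closest known reaction types are the anodic dehydrogenative C–O cyclisations of 2-arylbenzoic acids to benzocoumarins and of N-aryl amides to benzoxazoles, in which a carboxyl or amide oxygen, not an enol oxygen, captures the arene radical cation. Ring C closes as a six-membered ring by attack of O1 on C8a (6-exo-trig counted on the C8–C8a π bond), and the oxygen of the other carbonyl cannot compete because it could only form a four-membered ring. No stereocentre is formed. The step needs ring A to be oxidised before ring B and before the product: four methoxy groups against two methoxy groups plus an acetoxy group on a ring conjugated to a carbonyl should secure the first, and holding the potential at the first wave and stopping near 2 F/mol should secure the second. Attack at the methoxy-bearing C2 would be reversible because no proton can be lost there, and (CF3)2CHOH, a poor nucleophile that stabilises radical cations, should suppress solvent capture and intermolecular coupling at the low substrate concentration.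

Step 6
Reactants: 7 3'-acetoxy-5,6,7,8,4',5'-hexamethoxyflavone
Product: 8 3'-hydroxy-5,6,7,8,4',5'-hexamethoxyflavone [2-(3-hydroxy-4,5-dimethoxyphenyl)-5,6,7,8-tetramethoxy-4H-chromen-4-one]
Conditions: K2CO3 (0.2 equiv), CH3OH/CH2Cl2 (3:1), rt
Reagents that add atoms: none
Why: base-catalysed transesterification (methanolysis) of an aryl acetate, which is fast because phenoxide is a good leaving group, under conditions too mild to touch the six methyl ethers or to open the γ-pyrone.

**Compound list**

1 | 1,2,3,4-tetramethoxybenzene | COc1ccc(OC)c(OC)c1OC | starting material
2 | 1-(2,3,4,5-tetramethoxyphenyl)ethanone | CC(=O)c1cc(OC)c(OC)c(OC)c1OC | intermediate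
3 | 3-hydroxy-4,5-dimethoxybenzoic acid | COc1cc(C(=O)O)cc(O)c1OC | starting material
4 | 3-acetoxy-4,5-dimethoxybenzoic acid | COc1cc(C(=O)O)cc(OC(C)=O)c1OC | intermediate
5 | 3-acetoxy-4,5-dimethoxybenzoyl chloride | COc1cc(C(=O)Cl)cc(OC(C)=O)c1OC | intermediate
6 | 1-(3-acetoxy-4,5-dimethoxyphenyl)-3-(2,3,4,5-tetramethoxyphenyl)propane-1,3-dione | COc1cc(C(=O)CC(=O)c2cc(OC)c(OC)c(OC)c2OC)cc(OC(C)=O)c1OC | intermediate
7 | 3'-acetoxy-5,6,7,8,4',5'-hexamethoxyflavone | COc1cc(-c2cc(=O)c3c(OC)c(OC)c(OC)c(OC)c3o2)cc(OC(C)=O)c1OC | intermediate
8 | 3'-hydroxy-5,6,7,8,4',5'-hexamethoxyflavone | COc1cc(-c2cc(=O)c3c(OC)c(OC)c(OC)c(OC)c3o2)cc(O)c1OC | target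

**Step count**

Total steps: 6. Longest linear sequence: 5 steps (3 → 4 → 5 → 6 → 7 → 8; steps 2 to 6).

**Steps most likely to fail**

1. Step 5 (anodic ring closure). Electron removal may occur at the enol or at ring B instead of ring A and lead to intermolecular coupling at the central carbon. The flavone formed may also be oxidised further, or ipso attack at the methoxylated ortho carbon may cost a methoxy group. The fallback uses known chemistry, sets out from ketone 2 and comes back at 7. Ring bromination of 2 at its only free position with N-bromosuccinimide in CH3CN at rt should give 1-(2-bromo-3,4,5,6-tetramethoxyphenyl)ethanone F1. Acylation of F1 with acid chloride 5 under the conditions of step 4 should give 1-(3-acetoxy-4,5-dimethoxyphenyl)-3-(2-bromo-3,4,5,6-tetramethoxyphenyl)propane-1,3-dione F2. Intramolecular Ullmann-type O-arylation of the enolate of F2 (CuI 10 mol %, 1,10-phenanthroline 20 mol %, K2CO3, DMF, 90 °C), a known way from 1-(2-haloaryl)-1,3-diketones to flavones, should then close ring C and give 7. Any acetate lost under these basic conditions is harmless, because step 6 removes it in any case.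

2. Step 4 (C-acylation). O-acylation of the enolate, a second acylation of the diketonate or acetyl transfer from the aryl acetate may erode the C-acylation. The fallback replaces acylation by aldol addition and oxidation; it sets out from acid chloride 5 and ketone 2 and comes back at 6. Rosenmund reduction of 5 (H2 1 atm, Pd on BaSO4, 2,6-lutidine, THF, rt) should give 3-acetoxy-4,5-dimethoxybenzaldehyde F3. The lithium enolate of 2 (LiN(i-C3H7)2, THF, −78 °C) is added to F3 and quenched cold with acetic acid to give racemic 3-(3-acetoxy-4,5-dimethoxyphenyl)-3-hydroxy-1-(2,3,4,5-tetramethoxyphenyl)propan-1-one F4. Its carbinol centre is then removed by oxidation with Dess–Martin periodinane (CH2Cl2, rt) to give 6.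

3. Step 1 (Friedel–Crafts acetylation). Lewis-acid cleavage of the methyl ether ortho to the new carbonyl, or sluggish conversion of the crowded arene, may spoil the acylation. The fallback replaces electrophilic substitution by directed ortho-metalation; it sets out from 1 and comes back at 2. Lithiation of 1 next to a methoxy group (n-C4H9Li, TMEDA, THF, 0 °C) should give (2,3,4,5-tetramethoxyphenyl)lithium F5. This is acylated with N-methoxy-N-methylacetamide (−78 °C to 0 °C, then aqueous NH4Cl) to give 2 without any Lewis acid.

**Further compounds**

F1 | step 5 | 1-(2-bromo-3,4,5,6-tetramethoxyphenyl)ethanone | CC(=O)c1c(Br)c(OC)c(OC)c(OC)c1OC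
F2 | step 5 | 1-(3-acetoxy-4,5-dimethoxyphenyl)-3-(2-bromo-3,4,5,6-tetramethoxyphenyl)propane-1,3-dione | COc1cc(C(=O)CC(=O)c2c(Br)c(OC)c(OC)c(OC)c2OC)cc(OC(C)=O)c1OC
F3 | step 4 | 3-acetoxy-4,5-dimethoxybenzaldehyde | COc1cc(C=O)cc(OC(C)=O)c1OC
F4 | step 4 | racemic 3-(3-acetoxy-4,5-dimethoxyphenyl)-3-hydroxy-1-(2,3,4,5-tetramethoxyphenyl)propan-1-one | COc1cc(C(O)CC(=O)c2cc(OC)c(OC)c(OC)c2OC)cc(OC(C)=O)c1OC
F5 | step 1 | (2,3,4,5-tetramethoxyphenyl)lithium | [Li]c1cc(OC)c(OC)c(OC)c1OC
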